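**Strategy**

The route rests on cutting the CH2–CH2 bridge between C7 of the dibenzofuran and ring C (the carbon para to its OH). Because both bridge carbons are benzylic and at the same oxidation level, each is carried as an aryl nitrile and unveiled as an aldehyde. An intramolecular McMurry coupling of the dialdehyde then closes the 18-membered ring and creates the bridge as a stilbene in one operation; a final hydrogenation saturates it while removing both benzyl ethers. The precursor is an open-chain dibenzofuran-7-carbaldehyde tied through the C1 ethano bridge and the diaryl ether to a 4-benzyloxybenzaldehyde unit. The dibenzofuran arises by Suzuki coupling and fluoride displacement.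

Key step: step 9

Remark: dibenzofuran locants are used so that C1 carries the ethano bridge to the para-phenylene ring (ring D), C3 the oxygen and C7 the one-carbon unit; ring A is C1–C4, ring B is C6–C9, ring C is the catechol-derived ring. The alkene of 14 is assumed Z, the geometry the ring should favour; it is erased in step 10.

**Route**

Step 1
Reactants: 1 3-hydroxy-4-methoxybenzonitrile; 2 4-fluorobenzaldehyde
Product: 3 3-(4-formylphenoxy)-4-methoxybenzonitrile
Conditions: K2CO3, DMF, 130 °C
Reagents that add atoms: none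
Why: Nucleophilic aromatic substitution (SNAr) in which the phenoxide of 1 displaces fluoride para to the formyl group, which stabilises the Meisenheimer intermediate, while the nitrile is inert.

Step 2
Reactants: 3 3-(4-formylphenoxy)-4-methoxybenzonitrile; 4 diethyl (3,5-dimethoxybenzyl)phosphonate
Product: 5 (E)-3-{4-[2-(3,5-dimethoxyphenyl)ethenyl]phenoxy}-4-methoxybenzonitrile
Conditions: KOt-Bu, THF, 0 °C to rt
Reagents that add atoms: none
Why: Horner–Wadsworth–Emmons olefination of the non-enolisable aryl aldehyde by the benzylic phosphonate anion should give the E-stilbene, whose geometry is erased in step 3.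

Step 3
Reactants: 5 (E)-3-{4-[2-(3,5-dimethoxyphenyl)ethenyl]phenoxy}-4-methoxybenzonitrile
Product: 6 3-{4-[2-(3,5-dimethoxyphenyl)ethyl]phenoxy}-4-methoxybenzonitrile
Conditions: H2 (1 atm), Pd/C (10% Pd on carbon), EtOAc, rt
Reagents that add atoms: none
Why: Catalytic hydrogenation of the stilbene C=C is much faster than reduction of an aryl nitrile in neutral EtOAc at 1 atm, so the reaction is stopped after uptake of one equivalent of H2.

Step 4
Reactants: 6 3-{4-[2-(3,5-dimethoxyphenyl)ethyl]phenoxy}-4-methoxybenzonitrile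
Product: 7 3-{4-[2-(2-bromo-3,5-dimethoxyphenyl)ethyl]phenoxy}-4-methoxybenzonitrile
Conditions: NBS (1.0 equiv), MeCN, 0 °C, dark
Reagents that add atoms: N-bromosuccinimide, O=C1CCC(=O)N1Br
Why: Electrophilic aromatic bromination in which the 3,5-dimethoxyphenyl ring is by far the most electron-rich arene and reacts at C2 (ortho to one OMe, para to the other) and not at the more hindered carbon between the two OMe groups, the site pattern known for 5-alkylresorcinol dimethyl ethers.

Step 5
Reactants: 7 3-{4-[2-(2-bromo-3,5-dimethoxyphenyl)ethyl]phenoxy}-4-methoxybenzonitrile; 8 (4-cyano-2-fluorophenyl)boronic acid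
Product: 9 3-{4-[2-(4'-cyano-2'-fluoro-4,6-dimethoxybiphenyl-2-yl)ethyl]phenoxy}-4-methoxybenzonitrile
Conditions: Pd(OAc)2 (5 mol%), SPhos (2-dicyclohexylphosphino-2',6'-dimethoxybiphenyl, 10 mol%), K3PO4, toluene/H2O, 90 °C, 8 (2 equiv) added in portions
Reagents that add atoms: none
Why: Suzuki–Miyaura coupling in which the bulky electron-rich biarylphosphine on zerovalent palladium is suited to a tri-ortho-substituted biaryl and the excess of 8 offsets protodeboronation.

Step 6
Reactants: 9 3-{4-[2-(4'-cyano-2'-fluoro-4,6-dimethoxybiphenyl-2-yl)ethyl]phenoxy}-4-methoxybenzonitrile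
Product: 10 3-{4-[2-(4'-cyano-2'-fluoro-4,6-dihydroxybiphenyl-2-yl)ethyl]phenoxy}-4-hydroxybenzonitrile
Conditions: BBr3 (6 equiv), CH2Cl2, −78 °C to rt; then H2O
Reagents that add atoms: none
Why: Lewis-acid cleavage of all three aryl methyl ethers (O-complexation, then bromide attack at methyl), to which the nitriles, the aryl fluoride and the diaryl ether are stable.

Step 7
Reactants: 10 3-{4-[2-(4'-cyano-2'-fluoro-4,6-dihydroxybiphenyl-2-yl)ethyl]phenoxy}-4-hydroxybenzonitrile
Product: 12 3-(benzyloxy)-1-{2-[4-(2-benzyloxy-5-cyanophenoxy)phenyl]ethyl}dibenzofuran-7-carbonitrile, via dibenzofuran diphenol 11 (not isolated)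
Conditions: K2CO3 (5 equiv), NMP, 160 °C; cool to 60 °C, then BnBr (2.5 equiv)
Reagents that add atoms: benzyl bromide, BrCc1ccccc1
Why: Intramolecular SNAr in which only the phenoxide ortho to the biaryl bond can reach the C–F carbon of ring B (a closure known for 2'-fluorobiphenyl-2-ols and helped inductively by the meta nitrile) forms the furan, and Williamson O-benzylation of the two remaining phenoxides follows in the same pot.

Step 8
Reactants: 12 3-(benzyloxy)-1-{2-[4-(2-benzyloxy-5-cyanophenoxy)phenyl]ethyl}dibenzofuran-7-carbonitrile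
Product: 13 3-(benzyloxy)-1-{2-[4-(2-benzyloxy-5-formylphenoxy)phenyl]ethyl}dibenzofuran-7-carbaldehyde
Conditions: i-Bu2AlH (3 equiv), CH2Cl2, −78 °C to 0 °C; then 1 M HCl
Reagents that add atoms: water, O
Why: In this DIBAL nitrile reduction each nitrile takes up one hydride to give an N-aluminio aldimine that resists further reduction and is hydrolysed to the aldehyde on acidic work-up, while benzyl and diaryl ethers are inert.

Step 9
Reactants: 13 3-(benzyloxy)-1-{2-[4-(2-benzyloxy-5-formylphenoxy)phenyl]ethyl}dibenzofuran-7-carbaldehyde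
Product: 14 (Z)-stilbene macrocycle, the dibenzyl ether of asterelin A with a (Z)-CH=CH unit in place of the CH2–CH2 bridge between C7 of the dibenzofuran and ring C
Conditions: TiCl4 (12 equiv), Zn (24 equiv), THF, reflux; 13 added by syringe pump over 24 h (final about 1 mM); then H2O
Reagents that add atoms: none
Why: Low-valent titanium generated from TiCl4 and Zn reduces both formyl groups to ketyl radicals, which couple on the titanium surface to a cyclic titanium pinacolate; on heating this loses both oxygens to the oxophilic metal and leaves the C=C bond (McMurry coupling). The closest known reaction type is the intramolecular McMurry coupling of aromatic dialdehydes to cyclic stilbenes, established for cyclophanes and macrocyclic bis(bibenzyl) precursors. The 18-membered ring closes end to end by union of the two formyl carbons while both are bound to the same titanium surface, so the closure is templated. No stereocentre is formed, and the alkene geometry, expected Z because the ring has to turn back at C7, is erased in step 10. The step needs intra- over intermolecular coupling, which slow addition at about 1 mM should secure, and it needs no cross-selectivity because both ends are the same functional group at the same oxidation level. Benzyl ethers, the diaryl ether and the dibenzofuran should not react with the reagent.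

Step 10
Reactants: 14 (Z)-stilbene macrocycle
Product: 15 asterelin A
Conditions: H2 (1 atm), Pd/C (10% Pd on carbon), EtOAc/MeOH, rt
Reagents that add atoms: none
Why: One catalytic hydrogenation saturates the stilbene to the CH2–CH2 bridge and hydrogenolyses both benzyl ethers, while the diaryl ether and dibenzofuran C–O bonds are not cleaved under these conditions.

**Compound list**

1 | 3-hydroxy-4-methoxybenzonitrile | N#Cc1ccc(OC)c(O)c1 | starting material
2 | 4-fluorobenzaldehyde | O=Cc1ccc(F)cc1 | starting material
3 | 3-(4-formylphenoxy)-4-methoxybenzonitrile | N#Cc1ccc(OC)c(Oc2ccc(C=O)cc2)c1 | intermediate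
4 | diethyl (3,5-dimethoxybenzyl)phosphonate | CCOP(=O)(OCC)Cc1cc(OC)cc(OC)c1 | starting material
5 | (E)-3-{4-[2-(3,5-dimethoxyphenyl)ethenyl]phenoxy}-4-methoxybenzonitrile | N#Cc1ccc(OC)c(Oc2ccc(/C=C/c3cc(OC)cc(OC)c3)cc2)c1 | intermediate
6 | 3-{4-[2-(3,5-dimethoxyphenyl)ethyl]phenoxy}-4-methoxybenzonitrile | N#Cc1ccc(OC)c(Oc2ccc(CCc3cc(OC)cc(OC)c3)cc2)c1 | intermediate
7 | 3-{4-[2-(2-bromo-3,5-dimethoxyphenyl)ethyl]phenoxy}-4-methoxybenzonitrile | N#Cc1ccc(OC)c(Oc2ccc(CCc3cc(OC)cc(OC)c3Br)cc2)c1 | intermediate
8 | (4-cyano-2-fluorophenyl)boronic acid | OB(O)c1ccc(C#N)cc1F | starting material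
9 | 3-{4-[2-(4'-cyano-2'-fluoro-4,6-dimethoxybiphenyl-2-yl)ethyl]phenoxy}-4-methoxybenzonitrile | N#Cc1ccc(OC)c(Oc2ccc(CCc3cc(OC)cc(OC)c3-c3ccc(C#N)cc3F)cc2)c1 | intermediate
10 | 3-{4-[2-(4'-cyano-2'-fluoro-4,6-dihydroxybiphenyl-2-yl)ethyl]phenoxy}-4-hydroxybenzonitrile | N#Cc1ccc(O)c(Oc2ccc(CCc3cc(O)cc(O)c3-c3ccc(C#N)cc3F)cc2)c1 | intermediate
11 | 1-{2-[4-(5-cyano-2-hydroxyphenoxy)phenyl]ethyl}-3-hydroxydibenzofuran-7-carbonitrile (dibenzofuran diphenol, not isolated) | N#Cc1ccc(O)c(Oc2ccc(CCc3cc(O)cc4oc5cc(C#N)ccc5c34)cc2)c1 | intermediate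
12 | 3-(benzyloxy)-1-{2-[4-(2-benzyloxy-5-cyanophenoxy)phenyl]ethyl}dibenzofuran-7-carbonitrile | N#Cc1ccc(OCc2ccccc2)c(Oc2ccc(CCc3cc(OCc6ccccc6)cc4oc5cc(C#N)ccc5c34)cc2)c1 | intermediate
13 | 3-(benzyloxy)-1-{2-[4-(2-benzyloxy-5-formylphenoxy)phenyl]ethyl}dibenzofuran-7-carbaldehyde | O=Cc1ccc(OCc2ccccc2)c(Oc2ccc(CCc3cc(OCc6ccccc6)cc4oc5cc(C=O)ccc5c34)cc2)c1 | intermediate
14 | (Z)-stilbene macrocycle: asterelin A dibenzyl ether with a (Z)-CH=CH unit between C7 of the dibenzofuran and ring C | C(c1ccccc1)Oc1cc2c3c(c1)oc1cc(ccc13)/C=C\c1ccc(OCc3ccccc3)c(c1)Oc1ccc(cc1)CC2 | intermediate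
15 | asterelin A | Oc1cc2c3c(c1)oc1cc(ccc13)CCc1ccc(O)c(c1)Oc1ccc(cc1)CC2 | target

**Count and risks**

Total step count: 10. Longest linear sequence: 10 steps (1 to 15); 2, 4 and 8 enter as commercial inputs.

Steps most likely to fail:

Step 9. Intermolecular carbonyl coupling may outrun ring closure and lead to oligomerisation, or the reaction may stop at the pinacolate stage if the ring resists the deoxygenation geometry. The fallback sets out from 13 and replaces the kinetically controlled reductive coupling by a reversible metathesis. Double Wittig methylenation (Ph3PCH3Br, KOt-Bu, THF, 0 °C to rt) should give the bis-styrene 3-(benzyloxy)-1-{2-[4-(2-benzyloxy-5-ethenylphenoxy)phenyl]ethyl}-7-ethenyldibenzofuran F1. Ring-closing metathesis (second-generation Grubbs catalyst RuCl2(=CHPh)(PCy3)(H2IMes), toluene, 80 °C, about 1 mM, argon sparge) should then join the same two carbons with loss of ethene. Oligomers can re-enter the ring–chain equilibrium, and the fallback comes back to the route at 14.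

Step 5. Protodeboronation of the electron-poor ortho-fluoro boronic acid may outpace transmetalation to the hindered, electron-rich arylpalladium bromide. The fallback sets out from 7 and reverses the roles of the partners. Miyaura borylation (B2pin2, Pd(OAc)2, SPhos, KOAc, dioxane, 100 °C) should give the pinacol boronate 3-{4-[2-(3,5-dimethoxy-2-(4,4,5,5-tetramethyl-1,3,2-dioxaborolan-2-yl)phenyl)ethyl]phenoxy}-4-methoxybenzonitrile F2. Suzuki–Miyaura coupling of this with 4-bromo-3-fluorobenzonitrile (Pd(OAc)2, SPhos, K3PO4, toluene/H2O, 90 °C) uses a stable, easily inserted electrophile and comes back to the route at 9.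

Step 7. Fluoride displacement at a carbon activated only inductively may be sluggish, with nitrile hydrolysis on prolonged heating in carbonate. The fallback sets out from 7 and closes the furan by C–H oxygenation, not substitution.
- Suzuki–Miyaura coupling with (4-cyanophenyl)boronic acid (Pd(OAc)2, SPhos, K3PO4) should give 3-{4-[2-(4'-cyano-4,6-dimethoxybiphenyl-2-yl)ethyl]phenoxy}-4-methoxybenzonitrile F3.
- BBr3 (CH2Cl2, −78 °C to rt) should give the triphenol 3-{4-[2-(4'-cyano-4,6-dihydroxybiphenyl-2-yl)ethyl]phenoxy}-4-hydroxybenzonitrile F4.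
- Phenol-directed C–H activation by divalent palladium and C–O reductive elimination (Pd(OAc)2, 3-nitropyridine, tert-butyl peroxybenzoate, C6F6/1,3-dimethyl-2-imidazolidinone, 90 °C) should close the furan at either of the two equivalent ortho C–H bonds of the 4-cyanophenyl ring to give 11.
- Benzylation of 11 as in the second half of step 7 (K2CO3, BnBr, NMP, 60 °C) comes back to the route at 12.

**Further compounds**

F1 | step 9 | 3-(benzyloxy)-1-{2-[4-(2-benzyloxy-5-ethenylphenoxy)phenyl]ethyl}-7-ethenyldibenzofuran | C=Cc1ccc(OCc2ccccc2)c(Oc2ccc(CCc3cc(OCc6ccccc6)cc4oc5cc(C=C)ccc5c34)cc2)c1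
F2 | step 5 | 3-{4-[2-(3,5-dimethoxy-2-(4,4,5,5-tetramethyl-1,3,2-dioxaborolan-2-yl)phenyl)ethyl]phenoxy}-4-methoxybenzonitrile | N#Cc1ccc(OC)c(Oc2ccc(CCc3cc(OC)cc(OC)c3B4OC(C)(C)C(C)(C)O4)cc2)c1
F3 | step 7 | 3-{4-[2-(4'-cyano-4,6-dimethoxybiphenyl-2-yl)ethyl]phenoxy}-4-methoxybenzonitrile | N#Cc1ccc(OC)c(Oc2ccc(CCc3cc(OC)cc(OC)c3-c3ccc(C#N)cc3)cc2)c1
F4 | step 7 | 3-{4-[2-(4'-cyano-4,6-dihydroxybiphenyl-2-yl)ethyl]phenoxy}-4-hydroxybenzonitrile | N#Cc1ccc(O)c(Oc2ccc(CCc3cc(O)cc(O)c3-c3ccc(C#N)cc3)cc2)c1
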